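**Retrosynthetic overview**
- Aspidin is cut last at the two benzyl ethers of ring B and at the C1 butanoyl group of ring A (O-acylation, then acyl migration), which leaves the benzyl-protected dimer with a bare, enolised ring A.
- The strategy rests on ring A: a cyclohexa-2,4-dienone made of C6 (ketone), C1, C2 (O), C3 (CH2 bridge), C4 (O) and the quaternary C5 (CMe2), which sits next to the ketone and blocks aromatisation. Ring A is cut at C1–C6 and C2–C3 into ethoxyacetylene and a 2-(arylmethyl)-3-ethoxy-4,4-dimethylcyclobutenone (vinylketene annulation, 6π closure at C6–C5).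
- The cyclobutenone comes from dimethylketene and an arylmethyl ynol ether by [2+2] cycloaddition; the ynol ether comes from the ring B benzylic bromide and ethoxyethynylzinc chloride.
- Ring B is bought as 2,4,6-trihydroxytoluene; butyrylation, ketone-directed dibenzylation, methylation and formylation set its six substituents.
- Ring order: ring B (purchased arene), the four-membered ring (step 8), ring A (step 9).

Key step: step 9

Remark: ring A is drawn throughout in the enol tautomer of the target SMILES, and ethoxyacetylene is taken as its commercial solution in hexanes. Ar in short names means 2,6-bis(benzyloxy)-3-butanoyl-4-methoxy-5-methylphenyl.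

**Route**

Step 1
Reactants: 1 2,4,6-trihydroxytoluene; 2 butanoyl chloride
Product: 3 1-(2,4,6-trihydroxy-3-methylphenyl)butan-1-one
Conditions: AlCl3 (3.5 equiv), PhNO2/CH2Cl2, 0 → 50 °C; aq HCl
Reagents that add atoms: none
Why: Friedel–Crafts acylation of the phloroglucinol ring; the two free ring positions of 1 are equivalent and the first acyl group deactivates the ring against a second one.

Step 2
Reactants: 3 1-(2,4,6-trihydroxy-3-methylphenyl)butan-1-one
Product: 4 1-[4,6-bis(benzyloxy)-2-hydroxy-3-methylphenyl]butan-1-one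
Conditions: BnBr (2.1 equiv), K2CO3, acetone, reflux
Reagents that add atoms: benzyl bromide, BrCc1ccccc1
Why: Williamson etherification under weak base should take the non-chelated para hydroxyl and then the less hindered ortho hydroxyl (flanked by H), while the hydroxyl wedged between the methyl group and the ketone, held in the stronger hydrogen bond, should stay free.

Step 3
Reactants: 4 1-[4,6-bis(benzyloxy)-2-hydroxy-3-methylphenyl]butan-1-one
Product: 5 1-[4,6-bis(benzyloxy)-2-methoxy-3-methylphenyl]butan-1-one
Conditions: MeI, K2CO3, DMF, 50 °C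
Reagents that add atoms: iodomethane, CI
Why: Williamson methylation of the remaining chelated phenol needs only a polar aprotic solvent and mild heating, and K2CO3 is too weak to enolise the ketone for C-methylation.

Step 4
Reactants: 5 1-[4,6-bis(benzyloxy)-2-methoxy-3-methylphenyl]butan-1-one
Product: 7 2,6-bis(benzyloxy)-3-butanoyl-4-methoxy-5-methylbenzaldehyde, via aryl iminium chloride 6 (not isolated)
Conditions: POCl3, DMF, 0 → 70 °C; aq NaOAc
Reagents that add atoms: N,N-dimethylformamide, CN(C)C=O; water, O
Why: Vilsmeier–Haack formylation at the only free ring position, which is activated by two ortho benzyloxy groups and a para methoxy group, while the twisted, doubly ortho-substituted ketone deactivates little and reacts slowly at its α-carbon.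

Step 5
Reactants: 7 2,6-bis(benzyloxy)-3-butanoyl-4-methoxy-5-methylbenzaldehyde
Product: 8 1-[2,4-bis(benzyloxy)-3-(hydroxymethyl)-6-methoxy-5-methylphenyl]butan-1-one
Conditions: NaBH4 (0.5 equiv), THF/EtOH, −20 → 0 °C
Reagents that add atoms: none
Why: Chemoselective borohydride reduction; the aldehyde is far more electrophilic than the out-of-plane, doubly ortho-substituted aryl ketone, so a limited hydride charge at low temperature should reduce only the formyl group.

Step 6
Reactants: 8 1-[2,4-bis(benzyloxy)-3-(hydroxymethyl)-6-methoxy-5-methylphenyl]butan-1-one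
Product: 9 1-[2,4-bis(benzyloxy)-3-(bromomethyl)-6-methoxy-5-methylphenyl]butan-1-one
Conditions: CBr4, PPh3, CH2Cl2, 0 °C
Reagents that add atoms: tetrabromomethane, BrC(Br)(Br)Br
Why: Appel bromination converts the primary benzylic alcohol under neutral conditions that spare the benzyl ethers and the ketone; the bromide is used without long storage.

Step 7
Reactants: 9 1-[2,4-bis(benzyloxy)-3-(bromomethyl)-6-methoxy-5-methylphenyl]butan-1-one; 10 ethoxyacetylene
Product: 13 1-[2,4-bis(benzyloxy)-3-(3-ethoxyprop-2-yn-1-yl)-6-methoxy-5-methylphenyl]butan-1-one, via lithium ethoxyacetylide 11 (not isolated), via ethoxyethynylzinc chloride 12 (not isolated)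
Conditions: 10, n-BuLi, THF, −78 °C; ZnCl2, −78 → 0 °C; then 9, PdCl2(DPEphos) (3 mol %; DPEphos = (2-Ph2PC6H4)2O), THF, 0 °C → rt; NaHCO3 work-up
Reagents that add atoms: none
Why: Negishi coupling of an alkynylzinc with a benzylic bromide on zerovalent palladium formed from the divalent precatalyst; the zinc acetylide neither adds to nor enolises the hindered ketone, and the non-basic medium avoids propargyl-to-allene isomerisation.

Step 8
Reactants: 13 1-[2,4-bis(benzyloxy)-3-(3-ethoxyprop-2-yn-1-yl)-6-methoxy-5-methylphenyl]butan-1-one; 14 2-methylpropanoyl chloride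
Product: 16 2-[[2,6-bis(benzyloxy)-3-butanoyl-4-methoxy-5-methylphenyl]methyl]-3-ethoxy-4,4-dimethylcyclobut-2-en-1-one, via dimethylketene 15 (not isolated)
Conditions: 14 (3 equiv, slow addition), Et3N, THF, 50 °C
Reagents that add atoms: none
Why: Ketene–alkoxyalkyne [2+2] cycloaddition, the standard entry to 3-alkoxycyclobutenones; the nucleophilic alkyne carbon remote from oxygen attacks the ketene carbonyl carbon, which puts the arylmethyl group on C2, ethoxy on C3 and CMe2 on C4.

Step 9
Reactants: 16 2-[[2,6-bis(benzyloxy)-3-butanoyl-4-methoxy-5-methylphenyl]methyl]-3-ethoxy-4,4-dimethylcyclobut-2-en-1-one; 10 ethoxyacetylene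
Product: 20 4-[[2,6-bis(benzyloxy)-3-butanoyl-4-methoxy-5-methylphenyl]methyl]-3,5-diethoxy-6,6-dimethylcyclohexa-2,4-dien-1-one, via vinylketene 17 (not isolated), via vinylcyclobutenone 18 (not isolated), via dienylketene 19 (not isolated)
Conditions: 10 (5 equiv, in portions), toluene, 90 °C, sealed tube
Reagents that add atoms: none
Why: On heating, 16 opens by 4π electrocyclic cleavage of its C1–C4 bond to vinylketene 17, which adds the ynol ether in a [2+2] cycloaddition to give 4-vinylcyclobutenone 18, and a second 4π opening gives dienylketene 19. Ring A then closes by thermal disrotatory 6π electrocyclisation, the ketene carbon (C6) bonding to the CMe2 terminus (C5), so the new skeletal bonds are C6–C1 and C2–C3 and the two alkyne carbons become C1 and C2. The closest known reaction is the Danheiser cyclobutenone–alkyne annulation, in the form that stops at the 2,4-cyclohexadienone because the quaternary C5 blocks tautomerisation to a phenol. No stereocentre is formed, the gem-dimethyl terminus makes the sense of rotation irrelevant, and the reversible opening of 18 should drain through the isomer of 19 that can close. The step needs regiocontrol in the [2+2] event, which polarity provides: the unsubstituted, nucleophilic alkyne carbon bonds to the electrophilic ketene carbon, so ethoxy ends on C2 and hydrogen on C1. It also needs cross-reaction to outrun decay of 17, which an excess of the ketenophilic alkyne and a temperature below the onset of its loss of ethylene should secure.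

Step 10
Reactants: 20 4-[[2,6-bis(benzyloxy)-3-butanoyl-4-methoxy-5-methylphenyl]methyl]-3,5-diethoxy-6,6-dimethylcyclohexa-2,4-dien-1-one
Product: 21 4-[[2,6-bis(benzyloxy)-3-butanoyl-4-methoxy-5-methylphenyl]methyl]-3,5-dihydroxy-6,6-dimethylcyclohexa-2,4-dien-1-one
Conditions: 1 M aq HCl, THF, 40 °C
Reagents that add atoms: water, O
Why: Acid-catalysed hydrolysis of the vinylogous ester (C2) and of the dienyl ether (C4) gives the enolised 1,3,5-trione; benzyl ethers, aryl ketone and methylene bridge should be stable to dilute acid at this temperature.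

Step 11
Reactants: 21 4-[[2,6-bis(benzyloxy)-3-butanoyl-4-methoxy-5-methylphenyl]methyl]-3,5-dihydroxy-6,6-dimethylcyclohexa-2,4-dien-1-one; 2 butanoyl chloride
Product: 23 4-[[2,6-bis(benzyloxy)-3-butanoyl-4-methoxy-5-methylphenyl]methyl]-2-butanoyl-3,5-dihydroxy-6,6-dimethylcyclohexa-2,4-dien-1-one, via enol butanoate 22 (not isolated)
Conditions: 2 (1.1 equiv), Et3N, CH2Cl2, 0 °C; then DMAP (1 equiv), rt → 40 °C
Reagents that add atoms: none
Why: O-acylation of the acidic enol followed by DMAP-mediated O-to-C acyl transfer (the Fries-type migration used for 2-acylcyclohexane-1,3-diones) delivers the acyl group to C1, the only unsubstituted carbon between two carbonyls, where the product is held as a chelated β-triketone.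

Step 12
Reactants: 23 4-[[2,6-bis(benzyloxy)-3-butanoyl-4-methoxy-5-methylphenyl]methyl]-2-butanoyl-3,5-dihydroxy-6,6-dimethylcyclohexa-2,4-dien-1-one
Product: 24 aspidin
Conditions: H2 (1 atm), Pd/C (10 %), EtOAc, rt
Reagents that add atoms: none
Why: Hydrogenolysis of the two benzyl aryl ethers over palladium; the chelated aryl ketone, the enolised triketone and the C–C methylene bridge should not be reduced at 1 atm and room temperature.

**Compound list**
1 | 2,4,6-trihydroxytoluene | Cc1c(O)cc(O)cc1O | starting material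
2 | butanoyl chloride | CCCC(Cl)=O | starting material
3 | 1-(2,4,6-trihydroxy-3-methylphenyl)butan-1-one | CCCC(=O)c1c(O)cc(O)c(C)c1O | intermediate
4 | 1-[4,6-bis(benzyloxy)-2-hydroxy-3-methylphenyl]butan-1-one | CCCC(=O)c1c(O)c(C)c(OCc2ccccc2)cc1OCc1ccccc1 | intermediate
5 | 1-[4,6-bis(benzyloxy)-2-methoxy-3-methylphenyl]butan-1-one | CCCC(=O)c1c(OC)c(C)c(OCc2ccccc2)cc1OCc1ccccc1 | intermediate
6 | aryl iminium chloride, ArCH=NMe2+ Cl− (formed in the flask) | CCCC(=O)c1c(OC)c(C)c(OCc2ccccc2)c(C=[N+](C)C)c1OCc1ccccc1.[Cl-] | intermediate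
7 | 2,6-bis(benzyloxy)-3-butanoyl-4-methoxy-5-methylbenzaldehyde | CCCC(=O)c1c(OC)c(C)c(OCc2ccccc2)c(C=O)c1OCc1ccccc1 | intermediate
8 | 1-[2,4-bis(benzyloxy)-3-(hydroxymethyl)-6-methoxy-5-methylphenyl]butan-1-one | CCCC(=O)c1c(OC)c(C)c(OCc2ccccc2)c(CO)c1OCc1ccccc1 | intermediate
9 | 1-[2,4-bis(benzyloxy)-3-(bromomethyl)-6-methoxy-5-methylphenyl]butan-1-one | CCCC(=O)c1c(OC)c(C)c(OCc2ccccc2)c(CBr)c1OCc1ccccc1 | intermediate
10 | ethoxyacetylene | CCOC#C | starting material
11 | lithium ethoxyacetylide (formed in the flask) | CCOC#C[Li] | intermediate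
12 | ethoxyethynylzinc chloride (formed in the flask) | CCOC#C[Zn]Cl | intermediate
13 | 1-[2,4-bis(benzyloxy)-3-(3-ethoxyprop-2-yn-1-yl)-6-methoxy-5-methylphenyl]butan-1-one | CCOC#CCc1c(OCc2ccccc2)c(C)c(OC)c(C(=O)CCC)c1OCc1ccccc1 | intermediate
14 | 2-methylpropanoyl chloride | CC(C)C(Cl)=O | starting material
15 | dimethylketene (formed in the flask) | CC(C)=C=O | intermediate
16 | 2-[[2,6-bis(benzyloxy)-3-butanoyl-4-methoxy-5-methylphenyl]methyl]-3-ethoxy-4,4-dimethylcyclobut-2-en-1-one | CCOC1=C(Cc2c(OCc3ccccc3)c(C)c(OC)c(C(=O)CCC)c2OCc2ccccc2)C(=O)C1(C)C | intermediate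
17 | vinylketene, 2-(ArCH2)-3-ethoxy-4-methylpenta-1,3-dien-1-one (formed in the flask) | CCOC(=C(C)C)C(Cc1c(OCc2ccccc2)c(C)c(OC)c(C(=O)CCC)c1OCc1ccccc1)=C=O | intermediate
18 | vinylcyclobutenone, racemic 4-(ArCH2)-3-ethoxy-4-(1-ethoxy-2-methylprop-1-enyl)cyclobut-2-en-1-one (formed in the flask) | CCOC1=CC(=O)C1(Cc1c(OCc2ccccc2)c(C)c(OC)c(C(=O)CCC)c1OCc1ccccc1)C(OCC)=C(C)C | intermediate
19 | dienylketene, (3E)-4-(ArCH2)-3,5-diethoxy-6-methylhepta-1,3,5-trien-1-one, ketene arm cis to the ethoxyvinyl arm (formed in the flask) | O=C=C/C(OCC)=C(\C(OCC)=C(C)C)Cc1c(OCc2ccccc2)c(C)c(OC)c(C(=O)CCC)c1OCc1ccccc1 | intermediate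
20 | 4-[[2,6-bis(benzyloxy)-3-butanoyl-4-methoxy-5-methylphenyl]methyl]-3,5-diethoxy-6,6-dimethylcyclohexa-2,4-dien-1-one | O=C1C=C(OCC)C(Cc2c(OCc3ccccc3)c(C)c(OC)c(C(=O)CCC)c2OCc2ccccc2)=C(OCC)C1(C)C | intermediate
21 | 4-[[2,6-bis(benzyloxy)-3-butanoyl-4-methoxy-5-methylphenyl]methyl]-3,5-dihydroxy-6,6-dimethylcyclohexa-2,4-dien-1-one | O=C1C=C(O)C(Cc2c(OCc3ccccc3)c(C)c(OC)c(C(=O)CCC)c2OCc2ccccc2)=C(O)C1(C)C | intermediate
22 | enol butanoate of 21, drawn with butanoyl on the C2 oxygen of ring A (formed in the flask) | CCCC(=O)OC1=CC(=O)C(C)(C)C(O)=C1Cc1c(OCc2ccccc2)c(C)c(OC)c(C(=O)CCC)c1OCc1ccccc1 | intermediate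
23 | 4-[[2,6-bis(benzyloxy)-3-butanoyl-4-methoxy-5-methylphenyl]methyl]-2-butanoyl-3,5-dihydroxy-6,6-dimethylcyclohexa-2,4-dien-1-one | CCCC(=O)C1=C(O)C(Cc2c(OCc3ccccc3)c(C)c(OC)c(C(=O)CCC)c2OCc2ccccc2)=C(O)C(C)(C)C1=O | intermediate
24 | aspidin | CCCC(=O)C1=C(O)C(Cc2c(O)c(C)c(OC)c(C(=O)CCC)c2O)=C(O)C(C)(C)C1=O | target

**Step count**
Total steps: 12. Longest linear sequence: 12 steps (1 → 24).

**Steps most likely to fail**

1. Step 9 (annulation). The alkoxycyclobutenone may open too slowly at temperatures that ethoxyacetylene survives, since the alkyne loses ethylene on stronger heating. The vinylketene may also be diverted before it meets the alkyne, by a 1,5-hydrogen shift from a methyl group of the CMe2 terminus to the ketene carbon or by self-addition. Fallback, from 7 back to 23: ring A is brought in preformed. Commercial 1-(2,4,6-trihydroxyphenyl)butan-1-one is gem-dimethylated on carbon (MeI, NaOMe, MeOH) to 2-butanoyl-3,5-dihydroxy-6,6-dimethylcyclohexa-2,4-dien-1-one (butyrylfilicinic acid) F1. Aldehyde 7, F1 and Hantzsch ester (L-proline, CH2Cl2, rt) then undergo Knoevenagel condensation at the single free ring carbon of F1 and conjugate reduction of the alkylidene, which gives 23 directly; step 12 follows.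

2. Step 7 (ynol ether coupling). The benzylic ynol ether may be lost by hydration to the ester or by propargyl–allenyl isomerisation during coupling and isolation, and the hindered benzylic bromide may homocouple. Fallback, from 7 back to 16, bypassing steps 5 to 8: the four-membered ring is made first and the bridge bond second. 2-Methylpropanoyl chloride 14, Et3N and ethoxyacetylene 10 give 3-ethoxy-4,4-dimethylcyclobut-2-en-1-one F2, and dilute HCl hydrolyses it to 2,2-dimethylcyclobutane-1,3-dione F3. Aldehyde 7, F3 and Hantzsch ester (L-proline, CH2Cl2) give, by Knoevenagel condensation and conjugate reduction, 2-[[2,6-bis(benzyloxy)-3-butanoyl-4-methoxy-5-methylphenyl]methyl]-3-hydroxy-4,4-dimethylcyclobut-2-en-1-one F4. Acid-catalysed enol etherification (EtOH, TsOH cat., benzene, Dean–Stark) gives 16; the two carbonyls of F4 are equivalent, so one enol ether results.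

3. Step 4 (formylation). Ring attack at a position flanked by two benzyloxy groups may be sluggish, so that the chloroiminium reagent attacks the ketone enol instead (β-chlorovinyl aldehyde formation) or a benzyl ether is lost on prolonged heating. Fallback, from 5 back to 7: the ring is formylated as the free phenol. Hydrogenolysis of 5 (H2, Pd/C, EtOAc) gives 1-(4,6-dihydroxy-2-methoxy-3-methylphenyl)butan-1-one F5. Rieche formylation (Cl2CHOMe, TiCl4, CH2Cl2, 0 °C) at the single free position between the two hydroxyls gives 3-butanoyl-2,6-dihydroxy-4-methoxy-5-methylbenzaldehyde F6, and benzylation of both chelated phenols (BnBr, K2CO3, DMF, 60 °C) returns 7.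

**Further compounds**
F1 | step 9 | 2-butanoyl-3,5-dihydroxy-6,6-dimethylcyclohexa-2,4-dien-1-one (butyrylfilicinic acid) | CCCC(=O)C1=C(O)C=C(O)C(C)(C)C1=O
F2 | step 7 | 3-ethoxy-4,4-dimethylcyclobut-2-en-1-one | CCOC1=CC(=O)C1(C)C
F3 | step 7 | 2,2-dimethylcyclobutane-1,3-dione | CC1(C)C(=O)CC1=O
F4 | step 7 | 2-[[2,6-bis(benzyloxy)-3-butanoyl-4-methoxy-5-methylphenyl]methyl]-3-hydroxy-4,4-dimethylcyclobut-2-en-1-one | CCCC(=O)c1c(OC)c(C)c(OCc2ccccc2)c(CC2=C(O)C(C)(C)C2=O)c1OCc1ccccc1
F5 | step 4 | 1-(4,6-dihydroxy-2-methoxy-3-methylphenyl)butan-1-one | CCCC(=O)c1c(OC)c(C)c(O)cc1O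
F6 | step 4 | 3-butanoyl-2,6-dihydroxy-4-methoxy-5-methylbenzaldehyde | CCCC(=O)c1c(OC)c(C)c(O)c(C=O)c1O
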